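Put nothing into this flask at 25 min but L, if you add anything at all. X is the substrate, E the reagent, D the product and L the catalyst. In the proposed steps X and L give Q, Q binds L as G, and E turns G into D and frees L, while L + D gives Z, a form outside that round.

common to all: X 0.80 M; L 16 mM
- Tuesday's: E 0.64 M; temperature 5 °C; the very flask that is asked about, followed so far
- Thursday's: E 1.3 M; temperature −10 °C; run made earlier
- flask: E 0.640 M; temperature 5 °C; time 25 min

- Tuesday's (time / min: D / %, X / %): 1.50: 22, 60; 2.50: 34, 51; 4.00: 49, 37; 6.00: 56, 32; 8.00: 54, 30; 12.0: 58, 27; 20.0: 58, 29
- Thursday's (time / min: D / %, X / %): 3.00: 18, 62; 6.00: 39, 46; 10.0: 52, 35; 12.0: 64, 28; 15.0: 63, 29; 20.0: 69, 23; 25.0: 74, 17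

(readings scatter by 2 percentage points)

- D that was removed still counts
- steps that have been proposed: E + G -> L + D; X + L <-> L + Q; L + Q <-> G; L + D -> Z
- additions bring no volume worth counting

- north: at 25 min raise the temperature by 15 K, then wait 12 min
- north-west: at 25 min add L, 100% of the amount charged, then wait 12 min
- west: at 25 min take out 90% of the D then present, then wait 12 min
- south: at 25 min add E, 100% of the amount charged, then wait 12 min
- south-west: change nothing and wait 12 min more

- D, in percent of the X first charged, at 25 min
- the remedy with the largest gain of D, or "none" below 2 percentage points (north / north-west / west / south / south-west / none)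
- D present, with what was taken out counted in, in percent of the X first charged, after south
- D present, with what was taken out counted in, in percent of the X first charged, after south-west

Here is what you take over in Tuesday's flask. D stood at 56% after 6.00 min and at 58% after 20.0 min, a rise of 2 percentage points, which is one standard deviation of a reading. X still read 29% at that time, yet the rise in D faded into the scatter. So I read the stall as lost L, not as a kinetic order: both runs were charged with the same L, so no reading here compares amounts of L. The charges say the same:

E allows: 80.0% of the X charged

L delivered: 29.0 D per L charged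

That second line is the turnover number N, the D made per L charged up to the stall. My rule: at one temperature, with X and L as charged here, D stops at the smaller of the cap from E and N·L/X. E is the limiting reagent, but L stops this flask first. So expect D near 58% when you come.

Don't touch the heat, the E or the D, and don't simply wait: in the proposed steps Z has no way back to L. Fresh L can work on the 22 points of room still open.

The forecast gives 58% (56.5% to 59.5%), north-west as best, 58.3% after south and 58% after south-west: “Only fresh L helps.”

The flask gives 59.3%, and north-west gains 8.8 points. South ends at 59.3%, south-west at 59.3%.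

    E + G → L + D (k = 7.94 M⁻¹ s⁻¹, Ea = 52.0 kJ mol⁻¹)
    X + L ⇌ L + Q (K = 0.380, k = 0.920 M⁻¹ s⁻¹, Ea = 47.0 kJ mol⁻¹, ΔH = −13.0 kJ mol⁻¹)
    L + Q ⇌ G (K = 1.10 M⁻¹, k = 1.72 M⁻¹ s⁻¹, Ea = 50.0 kJ mol⁻¹, ΔH = −11.0 kJ mol⁻¹)
    L + D → Z (k = 0.0130 M⁻¹ s⁻¹, Ea = 62.0 kJ mol⁻¹)
    (constants at 5 °C)

The flask's D is 29.7 turnovers, beside the N of 29.0 read earlier. In the neighbour charged with 0.26 M of E, the cap is 32.5%, below N·L/X, and that flask holds D 30.5%, with E down to 0.143% of its charge and L at 1.79%. The asked flask has come to rest: at 25 min, L stands at 0.0337% of its charge, and 12 min more add 0.0053 points. At 250 min D reads 59.3%, with E still at 23.3% of its charge and X at 29.6%.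

The numbers in the tables come from a simulation from invented constants.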